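**Retrosynthetic overview**
1. Last C–C bond (key step): C6–CH2 of the hydroxy-isopentenyl chain, by Ni-catalysed radical ring-opening arylation of enantiopure (S)-2-isopropenyloxirane with a 6-iodoflavanone; MOM removal follows.
2. C2–aryl bond and the 2S centre: Rh-catalysed asymmetric 1,4-addition of 4-hydroxyphenylboronic acid to a 6-iodo-8-prenylchromone.
3. Pyranone ring (the only ring made): o-hydroxyacetophenone plus DMF-DMA; acetyl and prenyl go onto the two positions ortho to the single free phenol.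
4. A ring: resorcinol → bis-MOM ether → ortho-lithiation/iodination (future C6) → Ir C–H borylation/oxidation para to iodine (future O1), which tells the three oxygens apart.
5. Ring order: A and B rings are bought as benzenes, the C ring is closed at the chromone stage; the epoxide comes from methacrolein (Corey–Chaykovsky, then HKR).

Assumption: the absolute sense of the two catalyst-controlled steps (HKR, Rh addition) is assigned by analogy with the parent cases, not from a direct precedent on these substrates, and is confirmed on the first run by optical rotation and CD.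

**Route**

Step 1
Reactants: 1 resorcinol
Product: 2 1,3-bis(methoxymethoxy)benzene
Conditions: MOMCl (2.5 equiv), i-Pr2NEt (3 equiv), CH2Cl2, 0 °C → rt
Reagents that add atoms: chloromethyl methyl ether, COCCl
Why: Double O-alkylation of the phenol (acetal protection) installs the two ether groups that later direct metalation.

Step 2
Reactants: 2 1,3-bis(methoxymethoxy)benzene
Product: 4 2-iodo-1,3-bis(methoxymethoxy)benzene, via aryllithium 3 (not isolated)
Conditions: n-BuLi (1.1 equiv), THF, 0 °C → rt; then I2, −78 °C → rt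
Reagents that add atoms: iodine, II
Why: Directed ortho-metalation lithiates the C–H between the two OMOM groups by chelation, and iodine traps the aryllithium.

Step 3
Reactants: 4 2-iodo-1,3-bis(methoxymethoxy)benzene
Product: 6 4-iodo-3,5-bis(methoxymethoxy)phenol, via arylboronate 5 (not isolated)
Conditions: [Ir(OMe)(cod)]2 (1.5 mol %), dtbpy (3 mol %), B2pin2 (0.6 equiv), THF, 80 °C; then aq NaOH, 30% H2O2, 0 °C → rt
Reagents that add atoms: hydrogen peroxide, OO
Why: Sterically controlled Ir-catalysed C–H borylation takes the only C–H without an ortho substituent (para to iodine, Ar–I tolerated), and basic peroxide oxidation of the C–B bond gives the one free phenol that becomes O1.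

Step 4
Reactants: 6 4-iodo-3,5-bis(methoxymethoxy)phenol; 7 prenyl bromide
Product: 9 4-iodo-3,5-bis(methoxymethoxy)-2-(3-methylbut-2-en-1-yl)phenol, via sodium phenoxide 8 (not isolated)
Conditions: NaH (1.1 equiv), toluene, 0 °C; then 7 (1.05 equiv), rt
Reagents that add atoms: none
Why: ortho-C-alkylation of a sodium phenoxide in a non-polar solvent (tight ion pair, SN2 on the allylic bromide) goes to an ortho carbon because the para position is blocked by iodine.

Step 5
Reactants: 9 4-iodo-3,5-bis(methoxymethoxy)-2-(3-methylbut-2-en-1-yl)phenol; 10 acetyl chloride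
Product: 12 1-[2-hydroxy-5-iodo-4,6-bis(methoxymethoxy)-3-(3-methylbut-2-en-1-yl)phenyl]ethan-1-one, via magnesium phenolate 11 (not isolated)
Conditions: EtMgBr (1.0 equiv), Et2O → toluene, 0 °C; then 10 (1.1 equiv), toluene, 0 °C → rt
Reagents that add atoms: none
Why: Ortho-coordinated C-acylation of a bromomagnesium phenolate (chelate-controlled Friedel–Crafts-type acylation without a Lewis acid that would cleave MOM) takes the only free ring position.

Step 6
Reactants: 12 1-[2-hydroxy-5-iodo-4,6-bis(methoxymethoxy)-3-(3-methylbut-2-en-1-yl)phenyl]ethan-1-one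
Product: 14 6-iodo-5,7-bis(methoxymethoxy)-8-(3-methylbut-2-en-1-yl)-4H-chromen-4-one, via enaminone 13 (not isolated)
Conditions: DMF-DMA (3 equiv), toluene, 90 °C; then AcOH, 60 °C
Reagents that add atoms: N,N-dimethylformamide dimethyl acetal, COC(OC)N(C)C
Why: Enaminone formation at the methyl ketone and acid-promoted addition–elimination by the ortho phenol is the standard chromone synthesis, and since only the one free OH can close, prenyl ends at C8 and iodine at C6.

Step 7
Reactants: 15 4-bromophenol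
Product: 16 (4-hydroxyphenyl)boronic acid
Conditions: XPhos Pd G2 (1 mol %), XPhos (2 mol %), B2(OH)4 (1.5 equiv), KOAc (3 equiv), EtOH, 80 °C
Reagents that add atoms: tetrahydroxydiboron, OB(O)B(O)O
Why: Pd-catalysed Miyaura-type borylation of the aryl bromide with tetrahydroxydiboron tolerates the free phenol and gives the boronic acid directly.

Step 8
Reactants: 14 6-iodo-5,7-bis(methoxymethoxy)-8-(3-methylbut-2-en-1-yl)-4H-chromen-4-one; 16 (4-hydroxyphenyl)boronic acid
Product: 17 (2S)-2-(4-hydroxyphenyl)-6-iodo-5,7-bis(methoxymethoxy)-8-(3-methylbut-2-en-1-yl)-2,3-dihydro-4H-chromen-4-one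
Conditions: [Rh(OH)(cod)]2 (2.5 mol %), (S)-MeO-F12-BIPHEP (5.5 mol %), 16 (3 equiv), toluene/H2O 10:1, 40 °C
Reagents that add atoms: none
Why: Rh(I)-catalysed asymmetric 1,4-addition of an arylboronic acid (Hayashi–Miyaura type) to the chromone sets C2, the (S)-biaryl bisphosphine giving 2S by the same facial sense in which (S)-BINAP gives (S)-3-arylcyclohexanones, while the hindered electron-rich Ar–I is left alone by Rh(I).

Step 9
Reactants: 18 methacrolein
Product: 19 rac-2-(prop-1-en-2-yl)oxirane
Conditions: Me3S+ I− (1.1 equiv), KOt-Bu (1.1 equiv), DMSO, rt; then 18, 0 °C → rt; distil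
Reagents that add atoms: trimethylsulfonium iodide, C[S+](C)C.[I-]
Why: Corey–Chaykovsky epoxidation, in which the sulfonium ylide adds 1,2 to the non-enolisable enal and closes to the alkenyl oxirane (racemic).

Step 10
Reactants: 19 rac-2-(prop-1-en-2-yl)oxirane
Product: 20 (2S)-2-(prop-1-en-2-yl)oxirane
Conditions: (S,S)-(salen)Co(III)OAc (0.5 mol %), H2O (0.55 equiv), neat, 0 °C → rt; distil
Reagents that add atoms: none
Why: Jacobsen hydrolytic kinetic resolution hydrolyses the (R)-epoxide to the diol and leaves the volatile (S)-epoxide in high ee, which fixes the carbinol stereocentre of the target.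

Step 11
Reactants: 17 (2S)-2-(4-hydroxyphenyl)-6-iodo-5,7-bis(methoxymethoxy)-8-(3-methylbut-2-en-1-yl)-2,3-dihydro-4H-chromen-4-one; 20 (2S)-2-(prop-1-en-2-yl)oxirane
Product: 22 (2S)-6-[(2R)-2-hydroxy-3-methylbut-3-en-1-yl]-2-(4-hydroxyphenyl)-5,7-bis(methoxymethoxy)-8-(3-methylbut-2-en-1-yl)-2,3-dihydro-4H-chromen-4-one, via iodohydrin 21 (not isolated)
Conditions: NiI2 (10 mol %), 2,2'-bipyridine (10 mol %), NaI (25 mol %), Et3N·HCl (1.0 equiv), Zn (2 equiv), 20 (2 equiv), DMPU, 25 °C
Reagents that add atoms: none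
Why: Proposed new method: the Ni/iodide co-catalysed reductive cross-electrophile coupling of aryl halides with terminal epoxides (closest known reaction type, giving ArCH2CH(OH)R) is extended to an alkenyl epoxide and a 2,6-dialkoxyaryl iodide — iodide/Et3NH+ opens 20 at the unsubstituted CH2 to iodohydrin 21, halogen abstraction gives the primary β-hydroxyalkyl radical, ArNi(II) from oxidative addition into C6–I captures it and reductive elimination from Ni(III) forms the C6–CH2 bond; the C–O bond at the stereocentre is never broken, so (S)-20 gives the (2R)-carbinol (descriptor changes by CIP rank only) and C2 is untouched.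

Step 12
Reactants: 22 (2S)-6-[(2R)-2-hydroxy-3-methylbut-3-en-1-yl]-2-(4-hydroxyphenyl)-5,7-bis(methoxymethoxy)-8-(3-methylbut-2-en-1-yl)-2,3-dihydro-4H-chromen-4-one
Product: 23 (2S)-5,7-dihydroxy-6-[(2R)-2-hydroxy-3-methylbut-3-en-1-yl]-2-(4-hydroxyphenyl)-8-(3-methylbut-2-en-1-yl)-2,3-dihydro-4H-chromen-4-one
Conditions: HCl (1.25 M in MeOH), THF, 25–40 °C
Reagents that add atoms: none
Why: Acid-catalysed acetal methanolysis cleaves the two phenolic MOM ethers under conditions mild enough to leave the prenyl group, the secondary allylic alcohol and the C2 stereocentre untouched.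

**Compound list**
1 | resorcinol | Oc1cccc(O)c1 | starting material
2 | 1,3-bis(methoxymethoxy)benzene | COCOc1cccc(OCOC)c1 | intermediate
3 | [2,6-bis(methoxymethoxy)phenyl]lithium | [Li]c1c(OCOC)cccc1OCOC | intermediate
4 | 2-iodo-1,3-bis(methoxymethoxy)benzene | COCOc1cccc(OCOC)c1I | intermediate
5 | 2-[4-iodo-3,5-bis(methoxymethoxy)phenyl]-4,4,5,5-tetramethyl-1,3,2-dioxaborolane | COCOc1cc(B2OC(C)(C)C(C)(C)O2)cc(OCOC)c1I | intermediate
6 | 4-iodo-3,5-bis(methoxymethoxy)phenol | COCOc1cc(O)cc(OCOC)c1I | intermediate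
7 | prenyl bromide (1-bromo-3-methylbut-2-ene) | CC(C)=CCBr | starting material
8 | sodium 4-iodo-3,5-bis(methoxymethoxy)phenolate | [Na+].[O-]c1cc(OCOC)c(I)c(OCOC)c1 | intermediate
9 | 4-iodo-3,5-bis(methoxymethoxy)-2-(3-methylbut-2-en-1-yl)phenol | CC(C)=CCc1c(O)cc(OCOC)c(I)c1OCOC | intermediate
10 | acetyl chloride | CC(=O)Cl | starting material
11 | bromomagnesium 4-iodo-3,5-bis(methoxymethoxy)-2-(3-methylbut-2-en-1-yl)phenolate | CC(C)=CCc1c(O[Mg]Br)cc(OCOC)c(I)c1OCOC | intermediate
12 | 1-[2-hydroxy-5-iodo-4,6-bis(methoxymethoxy)-3-(3-methylbut-2-en-1-yl)phenyl]ethan-1-one | CC(=O)c1c(O)c(CC=C(C)C)c(OCOC)c(I)c1OCOC | intermediate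
13 | (2E)-3-(dimethylamino)-1-[2-hydroxy-5-iodo-4,6-bis(methoxymethoxy)-3-(3-methylbut-2-en-1-yl)phenyl]prop-2-en-1-one | CN(C)/C=C/C(=O)c1c(O)c(CC=C(C)C)c(OCOC)c(I)c1OCOC | intermediate
14 | 6-iodo-5,7-bis(methoxymethoxy)-8-(3-methylbut-2-en-1-yl)-4H-chromen-4-one | O=c1ccoc2c(CC=C(C)C)c(OCOC)c(I)c(OCOC)c12 | intermediate
15 | 4-bromophenol | Oc1ccc(Br)cc1 | starting material
16 | (4-hydroxyphenyl)boronic acid | OB(O)c1ccc(O)cc1 | intermediate
17 | (2S)-2-(4-hydroxyphenyl)-6-iodo-5,7-bis(methoxymethoxy)-8-(3-methylbut-2-en-1-yl)-2,3-dihydro-4H-chromen-4-one | Ic1c(OCOC)c(CC=C(C)C)c2c(c1OCOC)C(=O)C[C@@H](c1ccc(O)cc1)O2 | intermediate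
18 | methacrolein (2-methylprop-2-enal) | C=C(C)C=O | starting material
19 | rac-2-(prop-1-en-2-yl)oxirane | C=C(C)C1CO1 | intermediate
20 | (2S)-2-(prop-1-en-2-yl)oxirane | C=C(C)[C@H]1CO1 | intermediate
21 | (2S)-1-iodo-3-methylbut-3-en-2-ol | C=C(C)[C@H](O)CI | intermediate
22 | (2S)-6-[(2R)-2-hydroxy-3-methylbut-3-en-1-yl]-2-(4-hydroxyphenyl)-5,7-bis(methoxymethoxy)-8-(3-methylbut-2-en-1-yl)-2,3-dihydro-4H-chromen-4-one | C=C(C)[C@H](O)Cc1c(OCOC)c(CC=C(C)C)c2c(c1OCOC)C(=O)C[C@@H](c1ccc(O)cc1)O2 | intermediate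
23 | (2S)-5,7-dihydroxy-6-[(2R)-2-hydroxy-3-methylbut-3-en-1-yl]-2-(4-hydroxyphenyl)-8-(3-methylbut-2-en-1-yl)-2,3-dihydro-4H-chromen-4-one | C=C(C)[C@H](O)Cc1c(O)c(CC=C(C)C)c2c(c1O)C(=O)C[C@@H](c1ccc(O)cc1)O2 | target

**Count**
Total steps: 12. Longest linear sequence: 9 (steps 1–6, 8, 11, 12). Steps 7 and 9–10 are side branches.

**Three steps most likely to fail**

Step 11 (key radical coupling). Three things can go wrong. Iodide may open the alkenyl epoxide at the allylic carbon or in an SN2' sense, giving allylic iodides that couple to the wrong products. The homoallylic radical may undergo a 1,2-vinyl shift before Ni captures it. The aryl iodide, flanked by two OMOM groups, may add slowly to Ni and be reduced to Ar–H instead. The fallback sets out from 20 and 17 and comes back at 22, replacing the radical coupling by a polar Negishi coupling of a preformed, purified partner. Epoxide 20 is opened on purpose with LiI/AcOH in THF at 0 °C, and iodohydrin 21 is isolated and freed from any allylic isomer. Silylation (TBSCl, imidazole, DMF) gives tert-butyl{[(2S)-1-iodo-3-methylbut-3-en-2-yl]oxy}dimethylsilane F1. Zinc insertion (Zn dust, LiCl, THF, 25 °C) gives {(2S)-2-[(tert-butyldimethylsilyl)oxy]-3-methylbut-3-en-1-yl}zinc iodide F2. This is coupled with 17 under Pd(OAc)2/CPhos in THF/NMP at 40 °C, using excess F2 because the 4'-OH consumes one equivalent, to give (2S)-6-{(2R)-2-[(tert-butyldimethylsilyl)oxy]-3-methylbut-3-en-1-yl}-2-(4-hydroxyphenyl)-5,7-bis(methoxymethoxy)-8-(3-methylbut-2-en-1-yl)-2,3-dihydro-4H-chromen-4-one F3. HF·pyridine in THF removes the silyl group and gives 22.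

Step 5 (C-acetylation). O-acetylation may win over C-acylation at the crowded last ring position, and the HCl formed can attack the MOM and prenyl groups. The fallback sets out from 9 and comes back at 12, building the acetyl group in two C1 stages under non-acidic conditions. Magnesium-mediated ortho-formylation (MgCl2, Et3N, paraformaldehyde, MeCN, reflux) gives 2-hydroxy-5-iodo-4,6-bis(methoxymethoxy)-3-(3-methylbut-2-en-1-yl)benzaldehyde F4. MeMgBr (2.2 equiv, THF, −78 → 0 °C; no I/Mg exchange with this Grignard) gives 1-[2-hydroxy-5-iodo-4,6-bis(methoxymethoxy)-3-(3-methylbut-2-en-1-yl)phenyl]ethan-1-ol F5. MnO2 in CH2Cl2 (or Dess–Martin periodinane) oxidises the benzylic alcohol to 12.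

Step 4 (C-prenylation). O-alkylation and double C-alkylation compete, so the yield of mono-ortho product may be low. The fallback sets out from 6 and comes back at 9, going through the ether and rearranging it. O-prenylation (K2CO3, acetone, 7, rt) gives 2-iodo-1,3-bis(methoxymethoxy)-5-[(3-methylbut-2-en-1-yl)oxy]benzene F6. Montmorillonite K10 in CH2Cl2 at rt then induces the [1,3] O→C prenyl shift to the ortho carbon (para is blocked), giving 9.

**Further compounds**
F1 | step 11 | tert-butyl{[(2S)-1-iodo-3-methylbut-3-en-2-yl]oxy}dimethylsilane | C=C(C)[C@H](O[Si](C)(C)C(C)(C)C)CI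
F2 | step 11 | {(2S)-2-[(tert-butyldimethylsilyl)oxy]-3-methylbut-3-en-1-yl}zinc iodide | C=C(C)[C@H](O[Si](C)(C)C(C)(C)C)C[Zn]I
F3 | step 11 | (2S)-6-{(2R)-2-[(tert-butyldimethylsilyl)oxy]-3-methylbut-3-en-1-yl}-2-(4-hydroxyphenyl)-5,7-bis(methoxymethoxy)-8-(3-methylbut-2-en-1-yl)-2,3-dihydro-4H-chromen-4-one | C=C(C)[C@H](O[Si](C)(C)C(C)(C)C)Cc1c(OCOC)c(CC=C(C)C)c2c(c1OCOC)C(=O)C[C@@H](c1ccc(O)cc1)O2
F4 | step 5 | 2-hydroxy-5-iodo-4,6-bis(methoxymethoxy)-3-(3-methylbut-2-en-1-yl)benzaldehyde | O=Cc1c(O)c(CC=C(C)C)c(OCOC)c(I)c1OCOC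
F5 | step 5 | 1-[2-hydroxy-5-iodo-4,6-bis(methoxymethoxy)-3-(3-methylbut-2-en-1-yl)phenyl]ethan-1-ol (racemic) | CC(O)c1c(O)c(CC=C(C)C)c(OCOC)c(I)c1OCOC
F6 | step 4 | 2-iodo-1,3-bis(methoxymethoxy)-5-[(3-methylbut-2-en-1-yl)oxy]benzene | CC(C)=CCOc1cc(OCOC)c(I)c(OCOC)c1
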